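The readings were generated by integration from invented constants; scatter was added.

Rings cannot come from a step whose rate goes with both end groups: such a step takes a fixed share of what reacts, yet teal and grey, each consuming about 0.050 M of limiting reagent, end near 0.00107 M and 0.00560 M of rings, grey holding more.

| flask | first end groups | second end groups | remark | time |
|---|---|---|---|---|
| red | 0.10 M | 0.102 M | run made earlier |  |
| teal | 0.050 M | 0.102 M | run made earlier |  |
| ochre | 0.20 M | 0.102 M | run made earlier |  |
| grey | 0.10 M | 0.051 M | run made earlier |  |
| maple | 0.10 M (fed, over 2.5 h) | 0.102 M | all else is in the flask from the start; the feed brings no volume worth counting | 4.0 h |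
| birch | 0.10 M | 0.102 M (fed, over 2.5 h) | all else is in the flask from the start; the feed brings no volume worth counting | 4.0 h |
| larch | 0.10 M | 0.102 M | everything together at the start | 4.0 h |

| run | time / h | links / % | rings / % |
|---|---|---|---|
| red | 0.250 | 23.0 | 0.8 |
| red | 0.833 | 14.6 | 2.0 |
| red | 1.33 | 7.0 | 1.7 |
| red | 2.00 | 3.6 | 2.5 |
| red | 3.00 | 1.7 | 3.1 |
| red | 4.00 | 1.2 | 4.0 |
| teal | 0.250 | 25.6 | 0 |
| teal | 0.417 | 25.4 | 1.5 |
| teal | 0.667 | 21.1 | 1.8 |
| teal | 1.33 | 9.9 | 2.1 |
| teal | 2.00 | 3.9 | 2.3 |
| teal | 3.00 | 1.4 | 2.0 |
| ochre | 0.500 | 15.2 | 0.5 |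
| ochre | 1.00 | 5.5 | 2.5 |
| ochre | 1.50 | 1.7 | 4.3 |
| ochre | 2.00 | 0.8 | 4.8 |
| ochre | 2.50 | 0 | 4.0 |
| ochre | 3.00 | 0 | 3.8 |
| grey | 0.250 | 11.9 | 0.6 |
| grey | 0.500 | 12.4 | 1.8 |
| grey | 0.833 | 8.7 | 2.6 |
| grey | 1.50 | 4.3 | 3.9 |
| grey | 3.00 | 0 | 5.6 |

(readings scatter by 0.5 percentage points)

- which flask leads in share of links in links plus rings ("all alike" within 1.5 percentage points) (maple / birch / larch / all alike)
- share of links in links plus rings at the end, maple
- share of links in links plus rings at the end, birch
- share of links in links plus rings at the end, larch

- the numbers in the tables scatter by 0.5 percentage points (one standard deviation)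
- steps thought possible: first end groups + second end groups <-> links; first end groups + second end groups -> rings; links -> over-reaction product

Call the first and second end groups A and B, links L, rings Q. With the link step alone the share L/(L+Q) is 100 percent, and A and B follow the second-order law. Teal's late links fall at 1.17 /h over an excess of 0.0520 M, so the constant is g = 22.5 /M/h, and larch reaches A = 0.00999 M, B = 0.0120 M. For the feeds we join two ends: at the end of dosing we set consumption equal to feed, A = 0.0421 M, and the law carries on to A = 0.0174 M, B = 0.0194 M.

Now add the drain to over-reaction product: L becomes a stock, L = φAB. At teal's peak, between its first two readings, the law gives B = 0.0778 M, A = 0.0258 M, so φ = 6.35 /M, and L is 7.61 × 10⁻⁴ M in larch, 0.00214 M in either feed.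

Last come rings, at a rate kA while B lasts. The ring step uses B as well, so B falls at gAB + kA = gA(B+ρ), with ρ = k/g, and A cancels: with B present from the start, Q = ρ ln[(C+ρ)/(B+ρ)], C being its charge. This ring allowance ρ, the rings gained per unit fall of ln(B+ρ), reads from teal, dropping ρ beside the excess of B there, as 0.00158 M, which is far smaller than that excess; on grey, where B is the limiting reagent, it gives 0.00555 M. So larch holds 0.00322 M, maple 0.00253 M. Birch starts without B, so we multiply ρg by the area under A, straight from charge to Af across the feed, then the law's tail: 0.00774 M. Our shares: maple 45.8%, birch 21.7%, larch 19.1%.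

The forecast also names maple, but its shares stand higher than ours, at 53%, 29%, 25%, and it reads that “Rings lag and stop when links vanish”.

The flasks give 44.3% for maple, 23.7% for birch, 18.3% for larch, and maple leads.

    first end groups + second end groups ⇌ links (K = 120 /M, k = 0.00620 /M/s)
    first end groups + second end groups → rings, rate k2*[first end groups] as long as [second end groups] is above zero (k = 9.90 × 10⁻⁶ /s)
    links → over-reaction product (k = 8.70 × 10⁻⁴ /s)

In maple at 1.63 h the forward link step uses first end groups 38 times as fast as the ring step, with half-lives of 0.52 h against 19 h. Applied to the second end groups left in maple, 17% of their charge, ρ gives 2.72% of the first end groups charged as rings, and maple holds 2.91%. In a neighbouring flask, maple with 0.025 M of second end groups, those stand at 0% at the end; ρ gives 4.47%, and that flask holds 4.74%.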